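The numbers in the tables come from a simulation from invented constants, and the scatter is random.

in all of them: gas 120 mM (held)

| run | substrate | remark | time |
|---|---|---|---|
| maple | 0.12 M | run made earlier |  |
| cedar | 0.19 M | run made earlier |  |
| flask | 0.25 M |  | 15 d |

| run | time / d | intermediate / % | target / % |
|---|---|---|---|
| maple | 1.04 | 30.2 | 19.8 |
| maple | 1.67 | 41.8 | 32.8 |
| maple | 2.50 | 45.7 | 42.7 |
| maple | 4.00 | 45.4 | 45.9 |
| maple | 8.00 | 41.4 | 42.0 |
| maple | 12.0 | 38.0 | 37.5 |
| cedar | 1.04 | 27.3 | 17.7 |
| cedar | 1.67 | 37.6 | 29.7 |
| cedar | 2.50 | 45.9 | 40.4 |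
| cedar | 4.00 | 46.8 | 44.8 |
| cedar | 8.00 | 42.9 | 42.0 |
| cedar | 12.0 | 37.6 | 37.8 |

(standard deviation of a reading: 0.5 percentage points)

- at the start none of the gas is in solution

* when, up to 15 d, the flask holds most intermediate
* the amount of intermediate, in percent of the substrate charged, at that time

1. Slowness first: from 4.00 d to 12.0 d in the cedar run, the sum of [intermediate] and [target] decays at a leak rate of 0.0243 /d.

2. As a first guess, whatever is missing from that sum is [substrate]. Between 1.67 d and 2.50 d in cedar, this remainder falls at 1.05 /d, much faster than the leak.

3. The sum climbs while feed exceeds leak. Taking the sum as the whole charge, it tops out when [substrate] reaches a stop level, the leak rate over the substrate rate: 2.32% of the charge. I let intermediate, 51.1% of the sum at 4.00 d in cedar, peak with it.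

4. Counting time constants down from cedar's remainder at 2.50 d, then adding 0.207 d for the flask's larger charge, scaled from cedar's lag behind maple, gives 4.40 d.

5. The weak link is step 2, since the remainder counts leaked material as substrate. Adding the leak back gives cedar's clearing rate, a pseudo-first-order constant for substrate loss read from its readings, of 1.55 /d. The stop level becomes 1.57%. I commit for the flask to 3.71 d and 45.9%.

The forecast gives 3.6 d and 48%, noting “The peak is flat, so its time is loose”.

The flask peaks at 3.84 d with 46.4%. At 3.84 d its substrate stands at 2.43%, above the stop level of 1.57%.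

    substrate + reagent → intermediate + by-product (k = 0.600 /M/h)
    intermediate ⇌ target (K = 0.980, k = 0.0980 /h)
    intermediate ⇌ isomer of the product (K = 110, k = 0.00210 /h)
    gas ⇌ reagent, rate k4*(csat - [reagent]) (kL = 0.0720 /h)

The same flask left until 4.0 d runs 0.158 d past that point, so cedar's clearing rate, applied to this flask, takes 2.43% down to 1.90%. Computed, it holds 1.90% substrate and 46.3% intermediate.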